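# Proposed total synthesis of phlorofucofuroeckol A (31)

## Structural features

Phlorofucofuroeckol A (31) is an achiral, flat pentacyclic heteroarene, a [1]benzofuro[3,2-a]oxanthrene, in which a pentaoxygenated benzene (ring A) is joined through a 1,4-dioxin to a central benzene (ring B) that is fused through a furan to a third benzene (ring C). Rings A and C each carry a 3,5-dihydroxyphenoxy arm (at C4 and C9), and nine hydroxyls sit at C1, C3, C6, C10, C12 and on the arms. There is no stereocentre, so no neighbouring stereocentres have to be related and every selectivity problem is regiochemical. The free nonaphenol is electron-rich and oxidises readily under base and air, so the hydroxyls are kept as ethers until the last step, whereas the diaryl ether, furan and dioxin C–O bonds are robust. The real difficulty is ring B, which has a single CH (C7) and three oxygens in three roles: C5a–O and C12c–O are the dioxin oxygens and C6–O is a phenol. The unsymmetrical dioxin can in addition close in two orientations. The key step uses the fact that the four non-furan carbons of ring B, C12c(O)–C5a(O)–C6(OH)–C7(H), map onto the ester carbon, C2, C3 and C4 of a 2-alkoxyacetoacetate, so that a diene made from that ester can be added across C2=C3 of a benzofuran that already holds ring C and its arm.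

## Logic of the disconnections

**31 ⇒ 30.** Eight O–CH3 bonds and one O–Si bond are cut last. The free polyphenol would be oxidised in every basic or copper-mediated step, whereas 30 and its precursors are neutral ethers. The forward step must cleave all alkyl and silyl ethers and leave four diaryl ether bonds, the furan and the dioxin intact.

**30 ⇒ 28 + 29.** The aryl–O bond of the ring A arm (at the C4 oxygen) is cut. The arm is a symmetric six-carbon unit available as 29, and removing it leaves a single free phenol. The forward O-arylation must work on a phenol flanked by two ortho oxygens, and 28 may have no other free hydroxyl.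

**28 ⇒ 27.** The O–Si bond at C1 is cut. The C1 and C4 oxygens come from one quinone ring and must be told apart before the arm is attached; the silyl group does this and leaves one free phenol. The forward step needs site-selective silylation of the less hindered hydroxyl of 27.

**27 ⇒ 24 ⇒ 21 + 23.** The two C–O bonds joining ring A to the dioxin oxygens (O13–C13a, then O5–C4a) are cut and ring A is taken back to the quinone level. Ring A then becomes the six-carbon quinone 23, whose bromine-bearing carbon takes the first oxygen by addition–elimination and whose neighbouring CH takes the second by conjugate addition. The two ring B oxygens must react in a fixed order, or the dioxin forms in the wrong orientation; hence 21 has one free hydroxyl and the bay oxygen masked. The ring closure gives a hydroquinone that is prone to redox exchange, so the forward step passes through 25 and 26 in the flask, collects all material at the quinone level and ends with a reduction.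

**21 ⇒ 20 ⇒ 19.** A protecting-group relay: the cycloaddition delivers the bay hydroxyl free and its neighbour as a benzyl ether, and the annulation needs the reverse. The acetal in 20 must survive hydrogenolysis and carbonate and must come off under mild acid in the presence of a quinone.

**23 ⇒ 22.** The para C=O is cut; 23 is the para-oxidation product of 22.

**19 ⇒ 11 + 16 (key).** The C4–C4a and C1–C9b bonds of the dibenzofuran are cut, which opens ring B. This splits the core into 11, which holds ring C and its arm, and the four-carbon diene 16. Each oxygen of ring B arrives with its own substituent. The forward step needs regiocontrol by the nitro group, loss of nitrous acid, and aromatisation that keeps the C1 oxygen.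

**16 ⇒ 15 ⇒ 13 ⇒ 12.** The O–Si bond, the enol ether O–CH3 bond and the C2–C3 bond of the keto ester are cut. 13 is the acylation product of the enolate of 12, which avoids diazo chemistry. The forward steps must give O-methylation and γ-deprotonation.

**11 ⇒ 10 ⇒ 9 ⇒ 8.** The C3–N bond is cut and traced back through C3–B and C3–O(triflyl) to the ketone. Direct nitration of so electron-rich a benzofuran would go to C2 or to the arene rings, so the position is fixed by ipso substitution. The nitration must be chemoselective for the C–B carbon.

**8 ⇒ 7 ⇒ 5.** The acyl–aryl bond C3–C3a and the O1–C2 ether bond are cut. The oxygen tether forces ring closure at the only free ortho carbon of 5.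

**5 ⇒ 3 ⇒ 1 + 2.** The phenol oxygen is traced back to a formyl group and the diaryl ether C–O bond is cut. The formyl group of 1 first activates the ortho bromide for coupling with 2 and is then converted into the hydroxyl. The aryl group must migrate in the peracid oxidation.

## Other disconnections considered

**Alternative 1:** The cut removes the furan: the biaryl C–C bond between rings B and C and the furan O–C bond. Ring C comes from 2,6-dimethoxy-1,4-benzoquinone A2 and ring B from 7-methoxy-1,3-benzodioxol-5-ol A1. In the forward step, Cs2CO3 under air would make the phenoxide of A1 add through its ortho carbon to C3 of A2; reoxidation and displacement of the neighbouring methoxide by the phenoxide oxygen would give the dibenzofuranquinone A3.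

- In its favour: two simple partners, both furan bonds in one operation, no nitro, boron or triflate chemistry. A soft carbon nucleophile at the CH and a hard oxygen at the methoxy carbon is a well-matched pairing.
- On step economy to a dibenzofuran it is clearly the better plan: one step against the seven steps to 11, the three to 16 and the cycloaddition.
- Against it: A1 has two free ortho carbons, and only attack through C4 gives the right isomer. This is plausible on steric grounds but not secured.
- Ring C arrives without its arm. After reduction the two hydroquinone oxygens of A3 would have to be differentiated and the hindered one arylated, the same problem the chosen plan has on ring A.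
- The two dioxin oxygens of ring B are tied together as a methylenedioxy group and would be freed together. The orientation of the dioxin annulation is then uncontrolled.
- Comparison: the chosen plan is longer but delivers ring B with three distinguishable oxygens and ring C with its arm in place. Mechanistically both rest on addition to an electron-poor C=C followed by rearomatisation.

**Alternative 2:** The cut removes three C–C bonds of ring B (C5a–C6, C6–C7 and C7a–C12b). In the forward step, irradiation of the diazo ketone A4 would give a dioxinyl(aryl)ketene by Wolff rearrangement. This would add (2+2) to the tethered ethynyl ether; the cyclobutenone would open and close in a 6π process onto the dioxin CH, giving the fully assembled core A5 after tautomerisation.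

- In its favour: ring B and the furan close in one cascade with both arms and the dioxin in place. A5 is one global demethylation from 31.
- On endgame length it is clearly the better plan, and the unique ring B hydroxyl arrives free.
- Against it: A4 combines a diazo ketone, an aryl ethynyl ether and a 2-acyl-1,4-benzodioxin with both arms. Its synthesis moves the orientation problem of the unsymmetrical dioxin to an earlier stage without solving it.
- The one-atom tether would force the cyclobutenone to form fused to the incipient furan, which is strained. The carbene and ketene could be diverted by insertion or dimerisation, and the polyaryl ether chromophore would compete for light.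
- Comparison: both plans close ring B by a pericyclic step ending in aromatisation. The chosen plan uses a thermal reaction of a known type on a far simpler substrate, at the price of a longer sequence after the key step.

**Alternative 3:** The cut removes two C–C bonds of ring C (C8a–C9 and C12–C12a). In the forward step the diene A7, the bis(silyl enol ether) of methyl 4-(3,5-dimethoxyphenoxy)acetoacetate, would add across C2=C3 of the ring B nitrobenzofuran A6. Loss of nitrous acid and of methoxysilane would give the dibenzofuran A8.

- In its favour: the reaction type and regiochemical logic are those of the chosen key step, so in mechanism and precedent it is the equal of the chosen plan.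
- The arm travels on the diene, whose keto ester should come in one step from 2 and a 4-haloacetoacetate. On step economy for the arm-bearing ring it is the better plan, since no Ullmann coupling or peracid oxidation is needed.
- Against it: the nucleophilic diene terminus carries the aryloxy group and is more hindered and less reactive than the CH2 terminus of 16.
- A6 must already carry all three ring B oxygens, with the catechol masked as a methylenedioxy group. Its cleavage frees both dioxin oxygens at once, so the dioxin orientation is left uncontrolled.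
- Comparison: the chosen plan spends more steps on ring C but produces ring B with its oxygens differentiated, which is what the dioxin annulation requires.

Key step: step 11

**Remarks before the route**

- Assumption: 1, 2, 12, 22 and 29 are taken as commercial compounds.
- The atom mapping of the key step was checked against 31: the ester carbon of the diene becomes C12c (bay oxygen), the benzyloxy carbon C5a, the enol ether carbon C6 and the CH2 terminus C7.
- Design of the diene 16:
  - The ketene-acetal oxygen carries a labile trimethylsilyl group rather than a bulky silyl group, so that the bay oxygen emerges as a free phenol whichever way the ketal collapses.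
  - The C3 oxygen is a methyl enol ether rather than a silyl enol ether. An aryl silyl ether next to the catechol could migrate or cleave under the basic annulation and arylation steps, whereas the methyl ether falls in the final global deprotection at no extra cost.
- The dioxin is closed in two separate C–O bond formations in a fixed order rather than by direct annulation of the free catechol, whose two hydroxyls could react in either order.
- Locants: benzofuran numbering for 8–11, dibenzo[b,d]furan numbering for 17–25, and the numbering of the target skeleton for 26–31.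

## Route

Step 1
Reactants: 1 2-bromo-3,5-dimethoxybenzaldehyde; 2 3,5-dimethoxyphenol
Product: 3 2-(3,5-dimethoxyphenoxy)-3,5-dimethoxybenzaldehyde
Conditions: CuI (10 mol%), N,N-dimethylglycine·HCl (30 mol%), Cs2CO3, 1,4-dioxane, 100 °C
Reagents that add atoms: none
Why: Ullmann diaryl ether coupling; the ortho formyl group activates the C–Br bond and the phenol partner is unhindered.

Step 2
Reactants: 3 2-(3,5-dimethoxyphenoxy)-3,5-dimethoxybenzaldehyde
Product: 5 2-(3,5-dimethoxyphenoxy)-3,5-dimethoxyphenol, via aryl formate 4 (not isolated)
Conditions: mCPBA, CH2Cl2, 0 °C → rt; aq. NaHCO3 wash; then K2CO3 (cat.), MeOH, rt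
Reagents that add atoms: mCPBA O=C(OO)c1cccc(Cl)c1
Why: Baeyer–Villiger (Dakin-type) oxidation; the aryl group, made electron-rich by the ortho aryloxy substituent, migrates in the peracid adduct to give formate 4, which is methanolysed.

Step 3
Reactants: 5 2-(3,5-dimethoxyphenoxy)-3,5-dimethoxyphenol
Product: 7 2-[2-(3,5-dimethoxyphenoxy)-3,5-dimethoxyphenoxy]acetic acid, via ethyl ester 6 (not isolated)
Conditions: BrCH2CO2Et, K2CO3, acetone, reflux; then aq. NaOH, rt; HCl to pH 2
Reagents that add atoms: ethyl bromoacetate CCOC(=O)CBr; sodium hydroxide [Na+].[OH-]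
Why: Williamson etherification of the phenoxide followed by saponification in the same pot.

Step 4
Reactants: 7 2-[2-(3,5-dimethoxyphenoxy)-3,5-dimethoxyphenoxy]acetic acid
Product: 8 7-(3,5-dimethoxyphenoxy)-4,6-dimethoxy-1-benzofuran-3(2H)-one
Conditions: P2O5/MeSO3H, 25 °C
Reagents that add atoms: none
Why: Intramolecular Friedel–Crafts acylation; the tether allows only five-membered closure at the single free ortho carbon, which is activated by an ortho and a para methoxy group.

Step 5
Reactants: 8 7-(3,5-dimethoxyphenoxy)-4,6-dimethoxy-1-benzofuran-3(2H)-one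
Product: 9 7-(3,5-dimethoxyphenoxy)-4,6-dimethoxy-1-benzofuran-3-yl trifluoromethanesulfonate
Conditions: Tf2O, i-Pr2NEt, CH2Cl2, −78 → 0 °C
Reagents that add atoms: triflic anhydride O=S(=O)(OS(=O)(=O)C(F)(F)F)C(F)(F)F
Why: The ketone enolises to the aromatic 3-hydroxybenzofuran, which is O-sulfonylated (enol triflate formation).

Step 6
Reactants: 9 7-(3,5-dimethoxyphenoxy)-4,6-dimethoxy-1-benzofuran-3-yl trifluoromethanesulfonate
Product: 10 2-[7-(3,5-dimethoxyphenoxy)-4,6-dimethoxy-1-benzofuran-3-yl]-4,4,5,5-tetramethyl-1,3,2-dioxaborolane
Conditions: B2pin2, PdCl2(dppf) (5 mol%), KOAc, 1,4-dioxane, 85 °C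
Reagents that add atoms: bis(pinacolato)diboron CC1(C)OB(OC1(C)C)B1OC(C)(C)C(C)(C)O1
Why: Miyaura borylation of a heteroaryl triflate; oxidative addition into the enol-type C–O bond is easy and the acetate base avoids Suzuki homocoupling.

Step 7
Reactants: 10 2-[7-(3,5-dimethoxyphenoxy)-4,6-dimethoxy-1-benzofuran-3-yl]-4,4,5,5-tetramethyl-1,3,2-dioxaborolane
Product: 11 7-(3,5-dimethoxyphenoxy)-4,6-dimethoxy-3-nitro-1-benzofuran
Conditions: AgNO3, Me3SiCl, CH2Cl2, 0 °C → rt, dark
Reagents that add atoms: silver nitrate [Ag+].[O-][N+](=O)[O-]
Why: ipso-Nitration of a heteroarylboron compound by trimethylsilyl nitrate formed in the flask; the boron-bearing C3 is the most nucleophilic carbon of the molecule, so substitution should occur there before the methoxy arenes are attacked.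

Step 8
Reactants: 12 methyl 2-(benzyloxy)acetate
Product: 13 methyl 2-(benzyloxy)-3-oxobutanoate
Conditions: LiN(i-Pr)2, THF, −78 °C; then MeC(O)N(OMe)Me, −78 → −20 °C; aq. NH4Cl
Reagents that add atoms: N-methoxy-N-methylacetamide CC(=O)N(C)OC
Why: Crossed Claisen-type acylation of the ester enolate; the chelated tetrahedral adduct of the N-methoxy-N-methylamide prevents over-addition and quenching of the enolate by the product, which is racemic and configurationally labile.

Step 9
Reactants: 13 methyl 2-(benzyloxy)-3-oxobutanoate
Product: 15 methyl 2-(benzyloxy)-3-methoxybut-2-enoate, via dimethyl ketal 14 (not isolated)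
Conditions: HC(OMe)3, MeOH, H2SO4 (cat.), rt; then TsOH (cat.), toluene, 110 °C, MeOH distilled off
Reagents that add atoms: trimethyl orthoformate COC(OC)OC
Why: Acid-catalysed ketalisation and elimination of methanol to the enol ether; E/Z isomers and any 3-methoxybut-3-enoate isomer all converge on the same dienolate in step 10.

Step 10
Reactants: 15 methyl 2-(benzyloxy)-3-methoxybut-2-enoate
Product: 16 2-(benzyloxy)-1,3-dimethoxy-1-(trimethylsilyloxy)buta-1,3-diene
Conditions: LiN(i-Pr)2, THF, −78 °C; Me3SiCl, −78 °C → rt; filtered under argon, used crude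
Reagents that add atoms: chlorotrimethylsilane C[Si](C)(C)Cl
Why: γ-Deprotonation of the vinylogous ester and O-silylation of the dienolate, the standard preparation of 1-alkoxy-1-silyloxy dienes; the geometry of the ketene acetal is not controlled and does not matter.

Step 11
Reactants: 11 7-(3,5-dimethoxyphenoxy)-4,6-dimethoxy-3-nitro-1-benzofuran; 16 2-(benzyloxy)-1,3-dimethoxy-1-(trimethylsilyloxy)buta-1,3-diene
Product: 19 2-(benzyloxy)-6-(3,5-dimethoxyphenoxy)-3,7,9-trimethoxydibenzo[b,d]furan-1-ol, via nitro cycloadduct 17 (not isolated), via dihydro intermediate 18 (not isolated)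
Conditions: 16 (3 equiv), toluene, 115 °C, sealed tube, argon; then 1 M HCl–THF, rt
Reagents that add atoms: none
Why: Polar, strongly asynchronous Diels–Alder reaction of normal electron demand in which the nitro-activated C2=C3 bond of 11 is the dienophile: the unsubstituted CH2 terminus of 16 bonds to the electrophilic C2 (β to nitro) and the ketene-acetal carbon to C3, giving the cis-fused adduct 17. Thermal loss of nitrous acid from 17 (C4a–H, C9b–NO2) restores the furan in 18; the mixed methyl silyl ketal at C1 then ionises, methoxide leaving and taking the silyl group, and enolisation across C4 gives the arene, with the acid work-up cleaving any surviving silyl ether, so that C1 carries the free bay phenol, C2 the benzyl ether and C3 the methyl ether. The closest known reaction type is the thermal polar Diels–Alder reaction of 3-nitrobenzofurans with 1-alkoxy-3-silyloxy- and 1,3-bis(silyloxy)butadienes with loss of nitrous acid in the flask, together with the benzannulation of halo-quinones by 1-alkoxy-1-silyloxy dienes, in which the ketene-acetal oxygen likewise ends as a peri hydroxyl. Ring B is closed by the [4+2] cycloaddition itself (bonds C4–C4a and C1–C9b through a six-membered transition state; in the stepwise limit a Michael addition followed by six-membered closure of the nitronate onto the silyloxycarbenium ion). The three stereocentres of 17 (C1, C4a, C9b) are destroyed on aromatisation, so none has to be controlled. The step needs regioselectivity, secured by the nitro group at C3, which makes C2 the only electrophilic terminus, and by the unsubstituted nucleophilic terminus of the diene. It also needs chemoselectivity for the hetero-ring double bond, which the methoxy arenes cannot rival as dienophiles. The excess of 16 compensates for protodesilylation of the diene by the nitrous acid set free.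

Step 12
Reactants: 19 2-(benzyloxy)-6-(3,5-dimethoxyphenoxy)-3,7,9-trimethoxydibenzo[b,d]furan-1-ol
Product: 20 2-{[2-(benzyloxy)-6-(3,5-dimethoxyphenoxy)-3,7,9-trimethoxydibenzo[b,d]furan-1-yl]oxy}oxane
Conditions: 3,4-dihydro-2H-pyran, PPTS (cat.), CH2Cl2, rt
Reagents that add atoms: 3,4-dihydro-2H-pyran C1CCOC=C1
Why: Acid-catalysed addition of the phenol to the enol ether (tetrahydropyranyl acetal formation); the acetal is racemic at its new carbon, cannot migrate to the neighbouring oxygen, and withstands hydrogenolysis and carbonate.

Step 13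
Reactants: 20 2-{[2-(benzyloxy)-6-(3,5-dimethoxyphenoxy)-3,7,9-trimethoxydibenzo[b,d]furan-1-yl]oxy}oxane
Product: 21 6-(3,5-dimethoxyphenoxy)-3,7,9-trimethoxy-1-(oxan-2-yloxy)dibenzo[b,d]furan-2-ol
Conditions: H2 (1 atm), Pd/C, EtOAc, rt
Reagents that add atoms: none
Why: Hydrogenolysis of the benzyl ether; diaryl ethers, the furan and the acetal are inert, so only the C2 hydroxyl is freed.

Step 14
Reactants: 22 2-bromo-6-methoxyphenol
Product: 23 2-bromo-6-methoxy-1,4-benzoquinone
Conditions: K2[ON(SO3)2], KH2PO4 buffer, H2O–acetone, 0 °C → rt
Reagents that add atoms: potassium nitrosodisulfonate [K+].[K+].[O]N(S(=O)(=O)[O-])S(=O)(=O)[O-]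
Why: Oxidation of a 2,6-disubstituted phenol at its free para position to the para-quinone by the nitroxyl radical (Teuber reaction).

Step 15
Reactants: 21 6-(3,5-dimethoxyphenoxy)-3,7,9-trimethoxy-1-(oxan-2-yloxy)dibenzo[b,d]furan-2-ol; 23 2-bromo-6-methoxy-1,4-benzoquinone
Product: 24 2-{[6-(3,5-dimethoxyphenoxy)-3,7,9-trimethoxy-1-(oxan-2-yloxy)dibenzo[b,d]furan-2-yl]oxy}-6-methoxy-1,4-benzoquinone
Conditions: K2CO3, MeCN, 0 °C → rt, argon
Reagents that add atoms: none
Why: Addition–elimination (nucleophilic vinylic substitution) of the only free phenoxide at the bromine-bearing quinone carbon; bromide is lost irreversibly, whereas attack at the methoxy carbon or the CH positions is reversible for a hard oxygen nucleophile. With the bay oxygen masked, the first aryl ether bond can form only at O2 of the dibenzofuran.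

Step 16
Reactants: 24 2-{[6-(3,5-dimethoxyphenoxy)-3,7,9-trimethoxy-1-(oxan-2-yloxy)dibenzo[b,d]furan-2-yl]oxy}-6-methoxy-1,4-benzoquinone
Product: 27 9-(3,5-dimethoxyphenoxy)-3,6,10,12-tetramethoxy[1]benzofuro[3,2-a]oxanthrene-1,4-diol, via phenol quinone 25 (not isolated), via dioxin quinone 26 (not isolated)
Conditions: PPTS, acetone–H2O, 40 °C; then NaHCO3, MeCN–H2O, air, rt; then aq. Na2S2O4, EtOAc, rt, argon; organic phase dried and concentrated under argon
Reagents that add atoms: none
Why: Mild hydrolysis of the aryl acetal frees the bay phenol 25, whose oxygen closes the dioxin by six-membered oxa-Michael addition to the quinone CH next to the aryl ether carbon (C3 in benzoquinone numbering), the position β to the cross-conjugated and more electrophilic C1 carbonyl; ipso attack at the ether carbon would have to use the C4 carbonyl, which is deactivated as a doubly vinylogous ester. The first-formed hydroquinone is oxidised by air under bicarbonate and by exchange with unreacted 25, and air also returns any 25 reduced in that exchange, so that all material converges on quinone 26. Dithionite then reduces 26 to the hydroquinone 27, which is kept under argon and used at once.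

Step 17
Reactants: 27 9-(3,5-dimethoxyphenoxy)-3,6,10,12-tetramethoxy[1]benzofuro[3,2-a]oxanthrene-1,4-diol
Product: 28 1-[(tert-butyldimethylsilyl)oxy]-9-(3,5-dimethoxyphenoxy)-3,6,10,12-tetramethoxy[1]benzofuro[3,2-a]oxanthren-4-ol
Conditions: t-BuMe2SiCl (1.05 equiv), imidazole, DMF, 0 °C, argon
Reagents that add atoms: tert-butyldimethylsilyl chloride CC(C)(C)[Si](C)(C)Cl
Why: Sterically controlled mono-silylation of a hydroquinone; the C1 hydroxyl has a free ortho position, whereas the C4 hydroxyl is flanked by the methoxy group and a dioxin oxygen, so one equivalent of the bulky silyl chloride should go to O1.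

Step 18
Reactants: 28 1-[(tert-butyldimethylsilyl)oxy]-9-(3,5-dimethoxyphenoxy)-3,6,10,12-tetramethoxy[1]benzofuro[3,2-a]oxanthren-4-ol; 29 (3,5-dimethoxyphenyl)boronic acid
Product: 30 tert-butyl{[4,9-bis(3,5-dimethoxyphenoxy)-3,6,10,12-tetramethoxy[1]benzofuro[3,2-a]oxanthren-1-yl]oxy}dimethylsilane
Conditions: Cu(OAc)2, pyridine, 4 Å molecular sieves, CH2Cl2, air, rt
Reagents that add atoms: none
Why: Chan–Lam oxidative O-arylation (transmetalation to a cupric phenoxide, oxidation, C–O reductive elimination); it runs at room temperature under weakly basic conditions that spare the aryl silyl ether and is known to accept di-ortho-substituted phenols.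

Step 19
Reactants: 30 tert-butyl{[4,9-bis(3,5-dimethoxyphenoxy)-3,6,10,12-tetramethoxy[1]benzofuro[3,2-a]oxanthren-1-yl]oxy}dimethylsilane
Product: 31 phlorofucofuroeckol A (4,9-bis(3,5-dihydroxyphenoxy)[1]benzofuro[3,2-a]oxanthrene-1,3,6,10,12-pentol)
Conditions: BBr3 (excess), CH2Cl2, −78 °C → rt, argon; MeOH quench
Reagents that add atoms: none
Why: Lewis-acid-mediated ether cleavage: BBr3 coordinates each alkyl aryl ether oxygen and bromide attacks the methyl carbon (or silicon); the diaryl ether, furan and dioxin C(sp2)–O bonds offer no such site and remain. The methanolic HBr formed on quenching completes the desilylation.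

## Compound list

1 | 2-bromo-3,5-dimethoxybenzaldehyde | O=Cc1cc(OC)cc(OC)c1Br | starting material
2 | 3,5-dimethoxyphenol | COc1cc(O)cc(OC)c1 | starting material
3 | 2-(3,5-dimethoxyphenoxy)-3,5-dimethoxybenzaldehyde | O=Cc1cc(OC)cc(OC)c1Oc1cc(OC)cc(OC)c1 | intermediate
4 | 2-(3,5-dimethoxyphenoxy)-3,5-dimethoxyphenyl formate | O=COc1cc(OC)cc(OC)c1Oc1cc(OC)cc(OC)c1 | intermediate (not isolated)
5 | 2-(3,5-dimethoxyphenoxy)-3,5-dimethoxyphenol | Oc1cc(OC)cc(OC)c1Oc1cc(OC)cc(OC)c1 | intermediate
6 | ethyl 2-[2-(3,5-dimethoxyphenoxy)-3,5-dimethoxyphenoxy]acetate | CCOC(=O)COc1cc(OC)cc(OC)c1Oc1cc(OC)cc(OC)c1 | intermediate (not isolated)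
7 | 2-[2-(3,5-dimethoxyphenoxy)-3,5-dimethoxyphenoxy]acetic acid | OC(=O)COc1cc(OC)cc(OC)c1Oc1cc(OC)cc(OC)c1 | intermediate
8 | 7-(3,5-dimethoxyphenoxy)-4,6-dimethoxy-1-benzofuran-3(2H)-one | O=C1COc2c(Oc3cc(OC)cc(OC)c3)c(OC)cc(OC)c12 | intermediate
9 | 7-(3,5-dimethoxyphenoxy)-4,6-dimethoxy-1-benzofuran-3-yl trifluoromethanesulfonate | FC(F)(F)S(=O)(=O)Oc1coc2c(Oc3cc(OC)cc(OC)c3)c(OC)cc(OC)c12 | intermediate
10 | 2-[7-(3,5-dimethoxyphenoxy)-4,6-dimethoxy-1-benzofuran-3-yl]-4,4,5,5-tetramethyl-1,3,2-dioxaborolane | CC1(C)OB(OC1(C)C)c1coc2c(Oc3cc(OC)cc(OC)c3)c(OC)cc(OC)c12 | intermediate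
11 | 7-(3,5-dimethoxyphenoxy)-4,6-dimethoxy-3-nitro-1-benzofuran | [O-][N+](=O)c1coc2c(Oc3cc(OC)cc(OC)c3)c(OC)cc(OC)c12 | intermediate (key-step precursor)
12 | methyl 2-(benzyloxy)acetate | COC(=O)COCc1ccccc1 | starting material
13 | methyl 2-(benzyloxy)-3-oxobutanoate (racemic) | COC(=O)C(OCc1ccccc1)C(C)=O | intermediate
14 | methyl 2-(benzyloxy)-3,3-dimethoxybutanoate (racemic) | COC(=O)C(OCc1ccccc1)C(C)(OC)OC | intermediate (not isolated)
15 | methyl 2-(benzyloxy)-3-methoxybut-2-enoate (E/Z mixture; E isomer drawn) | COC(=O)/C(OCc1ccccc1)=C(/C)OC | intermediate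
16 | 2-(benzyloxy)-1,3-dimethoxy-1-(trimethylsilyloxy)buta-1,3-diene (mixture of ketene-acetal isomers; 1Z drawn) | CO/C(O[Si](C)(C)C)=C(/OCc1ccccc1)C(=C)OC | intermediate (key-step precursor)
17 | 2-(benzyloxy)-6-(3,5-dimethoxyphenoxy)-1,3,7,9-tetramethoxy-9b-nitro-1-(trimethylsilyloxy)-1,4,4a,9b-tetrahydrodibenzo[b,d]furan (cis-fused, racemic, C1 epimers) | COC1(O[Si](C)(C)C)C(OCc2ccccc2)=C(OC)CC2Oc3c(Oc4cc(OC)cc(OC)c4)c(OC)cc(OC)c3C12[N+](=O)[O-] | intermediate (not isolated)
18 | 2-(benzyloxy)-6-(3,5-dimethoxyphenoxy)-1,3,7,9-tetramethoxy-1-(trimethylsilyloxy)-1,4-dihydrodibenzo[b,d]furan (racemic) | COC1(O[Si](C)(C)C)C(OCc2ccccc2)=C(OC)Cc2oc3c(Oc4cc(OC)cc(OC)c4)c(OC)cc(OC)c3c12 | intermediate (not isolated)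
19 | 2-(benzyloxy)-6-(3,5-dimethoxyphenoxy)-3,7,9-trimethoxydibenzo[b,d]furan-1-ol | COc1cc2oc3c(Oc4cc(OC)cc(OC)c4)c(OC)cc(OC)c3c2c(O)c1OCc1ccccc1 | intermediate (key-step product)
20 | 2-{[2-(benzyloxy)-6-(3,5-dimethoxyphenoxy)-3,7,9-trimethoxydibenzo[b,d]furan-1-yl]oxy}oxane (racemic) | COc1cc2oc3c(Oc4cc(OC)cc(OC)c4)c(OC)cc(OC)c3c2c(OC2CCCCO2)c1OCc1ccccc1 | intermediate
21 | 6-(3,5-dimethoxyphenoxy)-3,7,9-trimethoxy-1-(oxan-2-yloxy)dibenzo[b,d]furan-2-ol (racemic) | COc1cc2oc3c(Oc4cc(OC)cc(OC)c4)c(OC)cc(OC)c3c2c(OC2CCCCO2)c1O | intermediate
22 | 2-bromo-6-methoxyphenol | COc1cccc(Br)c1O | starting material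
23 | 2-bromo-6-methoxy-1,4-benzoquinone | COC1=CC(=O)C=C(Br)C1=O | intermediate
24 | 2-{[6-(3,5-dimethoxyphenoxy)-3,7,9-trimethoxy-1-(oxan-2-yloxy)dibenzo[b,d]furan-2-yl]oxy}-6-methoxy-1,4-benzoquinone (racemic) | COc1cc2oc3c(Oc4cc(OC)cc(OC)c4)c(OC)cc(OC)c3c2c(OC2CCCCO2)c1OC1=CC(=O)C=C(OC)C1=O | intermediate
25 | 2-{[6-(3,5-dimethoxyphenoxy)-1-hydroxy-3,7,9-trimethoxydibenzo[b,d]furan-2-yl]oxy}-6-methoxy-1,4-benzoquinone | COc1cc2oc3c(Oc4cc(OC)cc(OC)c4)c(OC)cc(OC)c3c2c(O)c1OC1=CC(=O)C=C(OC)C1=O | intermediate (not isolated)
26 | 9-(3,5-dimethoxyphenoxy)-3,6,10,12-tetramethoxy[1]benzofuro[3,2-a]oxanthrene-1,4-dione | O=C1C(OC)=CC(=O)C2=C1Oc1c(OC)cc3oc4c(Oc5cc(OC)cc(OC)c5)c(OC)cc(OC)c4c3c1O2 | intermediate (not isolated)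
27 | 9-(3,5-dimethoxyphenoxy)-3,6,10,12-tetramethoxy[1]benzofuro[3,2-a]oxanthrene-1,4-diol | Oc1c(OC)cc(O)c2c1Oc1c(OC)cc3oc4c(Oc5cc(OC)cc(OC)c5)c(OC)cc(OC)c4c3c1O2 | intermediate
28 | 1-[(tert-butyldimethylsilyl)oxy]-9-(3,5-dimethoxyphenoxy)-3,6,10,12-tetramethoxy[1]benzofuro[3,2-a]oxanthren-4-ol | Oc1c(OC)cc(O[Si](C)(C)C(C)(C)C)c2c1Oc1c(OC)cc3oc4c(Oc5cc(OC)cc(OC)c5)c(OC)cc(OC)c4c3c1O2 | intermediate
29 | (3,5-dimethoxyphenyl)boronic acid | COc1cc(OC)cc(B(O)O)c1 | starting material
30 | tert-butyl{[4,9-bis(3,5-dimethoxyphenoxy)-3,6,10,12-tetramethoxy[1]benzofuro[3,2-a]oxanthren-1-yl]oxy}dimethylsilane | COc1cc(OC)cc(Oc2c(OC)cc(O[Si](C)(C)C(C)(C)C)c3c2Oc2c(OC)cc4oc5c(Oc6cc(OC)cc(OC)c6)c(OC)cc(OC)c5c4c2O3)c1 | intermediate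
31 | phlorofucofuroeckol A (4,9-bis(3,5-dihydroxyphenoxy)[1]benzofuro[3,2-a]oxanthrene-1,3,6,10,12-pentol) | Oc1cc(O)cc(Oc2c(O)cc(O)c3c2Oc2c(O)cc4oc5c(Oc6cc(O)cc(O)c6)c(O)cc(O)c5c4c2O3)c1 | target

## Step count and least certain steps

Total: 19 steps. Longest linear sequence: 15 steps (steps 1–7, 11–13, 15–19). Side branches: steps 8–10 (diene) and step 14 (quinone).

**1. Step 11 (key step).**
- What may go wrong: the cycloaddition may be slow, because the peri methoxy group twists the nitro group and C2 is donor-substituted. The diene may be destroyed by protodesilylation with the liberated nitrous acid before it reacts. The reaction may stall at the open-chain Michael adduct. The ketal may collapse with loss of silanol, which would methylate the bay oxygen.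
- Fallback (sets out from 11 and 16, returns at 19): the two C–C bonds are made one at a time. A Me3SiOTf-catalysed vinylogous Mukaiyama–Michael addition of 16 to C2 of 11 at −78 °C gives, after aqueous work-up, the Michael adduct F1. KOt-Bu in THF then closes ring B by intramolecular acylation of the nitronate with the methyl ester (Dieckmann-type) to the nitro ketone F2. This loses nitrite and enolises to 19. The bay oxygen is then the former ester carbonyl and cannot be lost.

**2. Step 16 (with the substitution of step 15).**
- What may go wrong: the dioxin orientation may be scrambled if the liberated bay phenoxide attacks the aryloxy-bearing quinone carbon reversibly (Smiles-type ether exchange through a spiro ketal) before the conjugate addition. In step 15, cine instead of ipso substitution would have the same effect. Quinone–hydroquinone exchange may strand uncyclised material at the hydroquinone level if air does not return it, and the electron-rich product may re-oxidise on contact with air during isolation, which would erode the selectivity of step 17.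
- Fallback (sets out from 2 and 11, returns at 31): ring A and its arm are carried in on the diene, and the dioxin is closed by copper catalysis on a non-electrophilic ring where no ether exchange can occur. Ullmann mono-coupling of 2 with 2,6-dibromo-3,5-dimethoxybenzaldehyde F3 gives the bromo aldehyde F4, and Baeyer–Villiger oxidation gives the bromophenol F5. O-Alkylation of F5 with methyl 2-chloro-3-oxobutanoate F6 (K2CO3, acetone) gives the aryloxy keto ester F7. Enol ether formation and silylation as in steps 9 and 10 give the enol ether F8 and the diene F9. Cycloaddition of F9 to 11 under the conditions of step 11 gives the bay phenol F10. Intramolecular Ullmann etherification of F10 (CuI, N,N-dimethylglycine, Cs2CO3, dioxane, 110 °C) joins the bay oxygen to the brominated carbon and gives the nonamethyl ether F11, which BBr3 converts into 31.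

**3. Step 7.**
- What may go wrong: the silyl nitrate may nitrate or oxidise the dimethoxyaryl rings in competition with the C–B carbon, and the electron-rich heteroaryl boronate may protodeboronate.
- Fallback (sets out from 9, returns at 11; no new compound, F0): palladium-catalysed coupling of the triflate with nitrite (Pd2(dba)3, t-BuBrettPhos, NaNO2, tris(3,6-dioxaheptyl)amine, t-BuOH, 110–130 °C). This uses a nucleophilic nitrogen source and no electrophilic nitrating agent.

**4. Step 18.**
- What may go wrong: transmetalation and C–O reductive elimination may be slow at the di-ortho-substituted phenol, so that protodeboronation and homocoupling of 29 and oxidation of the electron-rich phenol by the cupric salt take over.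
- Fallback (sets out from 28, returns at 30): metal-free arylation of the potassium phenoxide (KOt-Bu, THF, rt) with (3,5-dimethoxyphenyl)(2,4,6-trimethoxyphenyl)iodonium tosylate F12. The trimethoxyphenyl group serves as the non-transferred ligand.

**5. Step 19.**
- What may go wrong: cleavage of eight methyl ethers may be incomplete, because partly cleaved aryl borates precipitate, and the partly deprotected polyphenols may oxidise in air during work-up.
- Fallback (sets out from 30, returns at 31): Bu4NF removes the silyl group to give the phenol F13. The methyl ethers are then cleaved by SN2 attack of sodium dodecanethiolate on the methyl carbons (NMP, 130 °C, argon), followed by acidification under argon.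

## Further compounds

F1 | step 11 | methyl 2-(benzyloxy)-4-[7-(3,5-dimethoxyphenoxy)-4,6-dimethoxy-3-nitro-2,3-dihydro-1-benzofuran-2-yl]-3-methoxybut-2-enoate | COC(=O)C(OCc1ccccc1)=C(OC)CC1Oc2c(Oc3cc(OC)cc(OC)c3)c(OC)cc(OC)c2C1[N+](=O)[O-]
F2 | step 11 | 2-(benzyloxy)-6-(3,5-dimethoxyphenoxy)-3,7,9-trimethoxy-9b-nitro-4a,9b-dihydrodibenzo[b,d]furan-1(4H)-one | COC1=C(OCc2ccccc2)C(=O)C2([N+](=O)[O-])C(C1)Oc1c(Oc3cc(OC)cc(OC)c3)c(OC)cc(OC)c12
F3 | step 16 | 2,6-dibromo-3,5-dimethoxybenzaldehyde | O=Cc1c(Br)c(OC)cc(OC)c1Br
F4 | step 16 | 2-bromo-6-(3,5-dimethoxyphenoxy)-3,5-dimethoxybenzaldehyde | O=Cc1c(Br)c(OC)cc(OC)c1Oc1cc(OC)cc(OC)c1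
F5 | step 16 | 2-bromo-6-(3,5-dimethoxyphenoxy)-3,5-dimethoxyphenol | Oc1c(Br)c(OC)cc(OC)c1Oc1cc(OC)cc(OC)c1
F6 | step 16 | methyl 2-chloro-3-oxobutanoate | COC(=O)C(Cl)C(C)=O
F7 | step 16 | methyl 2-[2-bromo-6-(3,5-dimethoxyphenoxy)-3,5-dimethoxyphenoxy]-3-oxobutanoate | COC(=O)C(Oc1c(Br)c(OC)cc(OC)c1Oc1cc(OC)cc(OC)c1)C(C)=O
F8 | step 16 | methyl 2-[2-bromo-6-(3,5-dimethoxyphenoxy)-3,5-dimethoxyphenoxy]-3-methoxybut-2-enoate | COC(=O)C(Oc1c(Br)c(OC)cc(OC)c1Oc1cc(OC)cc(OC)c1)=C(C)OC
F9 | step 16 | 2-[2-bromo-6-(3,5-dimethoxyphenoxy)-3,5-dimethoxyphenoxy]-1,3-dimethoxy-1-(trimethylsilyloxy)buta-1,3-diene | COC(O[Si](C)(C)C)=C(Oc1c(Br)c(OC)cc(OC)c1Oc1cc(OC)cc(OC)c1)C(=C)OC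
F10 | step 16 | 2-[2-bromo-6-(3,5-dimethoxyphenoxy)-3,5-dimethoxyphenoxy]-6-(3,5-dimethoxyphenoxy)-3,7,9-trimethoxydibenzo[b,d]furan-1-ol | COc1cc2oc3c(Oc4cc(OC)cc(OC)c4)c(OC)cc(OC)c3c2c(O)c1Oc1c(Br)c(OC)cc(OC)c1Oc1cc(OC)cc(OC)c1
F11 | step 16 | 4,9-bis(3,5-dimethoxyphenoxy)-1,3,6,10,12-pentamethoxy[1]benzofuro[3,2-a]oxanthrene | COc1cc(OC)cc(Oc2c(OC)cc(OC)c3c2Oc2c(OC)cc4oc5c(Oc6cc(OC)cc(OC)c6)c(OC)cc(OC)c5c4c2O3)c1
F0 | step 7 | none | none
F12 | step 18 | (3,5-dimethoxyphenyl)(2,4,6-trimethoxyphenyl)iodonium 4-methylbenzenesulfonate | COc1cc(OC)cc([I+]c2c(OC)cc(OC)cc2OC)c1.Cc1ccc(cc1)S([O-])(=O)=O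
F13 | step 19 | 4,9-bis(3,5-dimethoxyphenoxy)-3,6,10,12-tetramethoxy[1]benzofuro[3,2-a]oxanthren-1-ol | COc1cc(OC)cc(Oc2c(OC)cc(O)c3c2Oc2c(OC)cc4oc5c(Oc6cc(OC)cc(OC)c6)c(OC)cc(OC)c5c4c2O3)c1
A1 | alternative 1 | 7-methoxy-1,3-benzodioxol-5-ol | COc1cc(O)cc2OCOc12
A2 | alternative 1 | 2,6-dimethoxy-1,4-benzoquinone | COC1=CC(=O)C=C(OC)C1=O
A3 | alternative 1 | 3,7-dimethoxy-8,9-(methylenedioxy)dibenzo[b,d]furan-1,4-dione | COC1=CC(=O)c2c(oc3cc(OC)c4OCOc4c23)C1=O
A4 | alternative 2 | 2-diazo-2-[3-(3,5-dimethoxyphenoxy)-2-(ethynyloxy)-4,6-dimethoxyphenyl]-1-[5-(3,5-dimethoxyphenoxy)-6,8-dimethoxy-1,4-benzodioxin-2-yl]ethan-1-one | COc1cc(OC)cc(Oc2c(OC)cc(OC)c3OC(C(=O)C(=[N+]=[N-])c4c(OC)cc(OC)c(Oc5cc(OC)cc(OC)c5)c4OC#C)=COc23)c1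
A5 | alternative 2 | 4,9-bis(3,5-dimethoxyphenoxy)-1,3,10,12-tetramethoxy[1]benzofuro[3,2-a]oxanthren-6-ol | COc1cc(OC)cc(Oc2c(OC)cc(OC)c3c2Oc2c(O)cc4oc5c(Oc6cc(OC)cc(OC)c6)c(OC)cc(OC)c5c4c2O3)c1
A6 | alternative 3 | 6-methoxy-4,5-(methylenedioxy)-3-nitro-1-benzofuran | [O-][N+](=O)c1coc2cc(OC)c3OCOc3c12
A7 | alternative 3 | 4-(3,5-dimethoxyphenoxy)-1-methoxy-1,3-bis(trimethylsilyloxy)buta-1,3-diene | COC(O[Si](C)(C)C)=CC(O[Si](C)(C)C)=COc1cc(OC)cc(OC)c1
A8 | alternative 3 | 4-(3,5-dimethoxyphenoxy)-7-methoxy-8,9-(methylenedioxy)dibenzo[b,d]furan-1,3-diol | Oc1cc(O)c(Oc2cc(OC)cc(OC)c2)c2oc3cc(OC)c4OCOc4c3c12
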